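## Retrosynthetic overview

1. The 2,2-dimethylpyran at C7–C8 is the last ring. It comes from a 7-O-(1,1-dimethylpropargyl) flavone by an aryl propargyl [3,3] Claisen shift, a 1,5-H shift and an oxa-6π electrocyclisation.
2. Pyrone ring C comes from C-acylation of a benzoxepinone enolate with a ring-A salicylate acetonide that already carries the propargyl ether, followed by acid cyclodehydration. Ring A is symmetric at that point, so only one pyrone can form.
3. The oxepine comes from an intramolecular SNAr of a secondary alkoxide on an ortho-fluoroaryl ketone. The C–O bond at the stereocentre is never broken.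
4. The fluoroaryl keto diol comes from an aryllithium and (R)-5-(2-hydroxypropan-2-yl)butyrolactone. That lactone comes from (R)-5-oxotetrahydrofuran-2-carboxylic acid (D-glutamic acid series) and 2 MeMgBr.
5. Ring order: oxepine on ring B, then pyrone C joining ring A, then the pyran.

Assumption: the four numbered starting materials, including the acetonide of 2,4,6-trihydroxybenzoic acid, are taken as catalogue compounds.

## Route

Step 1
Reactants: 1 (2R)-5-oxotetrahydrofuran-2-carboxylic acid
Product: 2 ethyl (2R)-5-oxotetrahydrofuran-2-carboxylate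
Conditions: EtOH, p-TsOH·H2O (cat.), toluene, reflux, Dean–Stark
Reagents that add atoms: ethanol, CCO
Why: Fischer esterification with azeotropic water removal breaks no bond at the stereocentre bought with 1 and does not enolise it under acid, so (R) is kept.

Step 2
Reactants: 2 ethyl (2R)-5-oxotetrahydrofuran-2-carboxylate
Product: 3 (5R)-5-(2-hydroxypropan-2-yl)dihydrofuran-2(3H)-one
Conditions: MeMgBr (2.1 equiv), THF, −78 to −30 °C; then 1 M HCl, 0 °C
Reagents that add atoms: methylmagnesium bromide, C[Mg]Br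
Why: The double Grignard addition is chemoselective at low temperature for the exocyclic ester, which is activated by its α-acyloxy group and by chelation (the same preference is seen when borohydride reduces this ester), and addition outruns enolisation so (R) is kept.

Step 3
Reactants: 4 4-bromo-3-fluorophenol
Product: 5 1-bromo-2-fluoro-4-(methoxymethoxy)benzene
Conditions: NaH, MOMCl, THF, 0 °C to rt
Reagents that add atoms: chloromethyl methyl ether, COCCl
Why: Williamson-type O-alkylation masks the acidic phenol as a MOM acetal, which tolerates organolithium and alkoxide chemistry and keeps ring B from becoming a deactivating phenoxide.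

Step 4
Reactants: 5 1-bromo-2-fluoro-4-(methoxymethoxy)benzene (2.2 equiv); 3 (5R)-5-(2-hydroxypropan-2-yl)dihydrofuran-2(3H)-one
Product: 7 (4R)-1-[2-fluoro-4-(methoxymethoxy)phenyl]-4,5-dihydroxy-5-methylhexan-1-one, via aryllithium 6 (not isolated)
Conditions: n-BuLi (2.2 equiv), THF, −78 °C, 20 min; add 3, −78 °C, 1 h; then H2O
Reagents that add atoms: n-butyllithium, [Li]CCCC (lithium of 6 only)
Why: Bromine–lithium exchange is followed by aryllithium addition to the lactone carbonyl (one equivalent is spent on the tertiary OH), the lithium hemiketal survives at −78 °C so no second addition occurs, and only the acyl C–O bond opens so (R) is retained.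

Step 5
Reactants: 7 (4R)-1-[2-fluoro-4-(methoxymethoxy)phenyl]-4,5-dihydroxy-5-methylhexan-1-one
Product: 8 (2R)-2-(2-hydroxypropan-2-yl)-8-(methoxymethoxy)-3,4-dihydro-1-benzoxepin-5(2H)-one
Conditions: NaH (1.2 equiv), DMF (0.02 M), 0 to 70 °C
Reagents that add atoms: none
Why: In this intramolecular SNAr (addition–elimination) the secondary alkoxide attacks the fluorinated carbon ortho to the activating ketone to close the seven-membered ring, which is favoured over the eight-membered ring from the hindered tertiary alkoxide, and the C–O bond of the stereocentre stays intact so (R) is retained.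

Step 6
Reactants: 9 5,7-dihydroxy-2,2-dimethyl-4H-1,3-benzodioxin-4-one; 10 3-chloro-3-methylbut-1-yne (2 equiv)
Product: 11 5-hydroxy-2,2-dimethyl-7-[(2-methylbut-3-yn-2-yl)oxy]-4H-1,3-benzodioxin-4-one
Conditions: K2CO3, KI (cat.), CuI (cat.), acetone, reflux, N2
Reagents that add atoms: none
Why: Copper-assisted propargylic O-alkylation takes place only at the free, acidic 7-OH because the 5-OH is hydrogen-bonded to the carbonyl, and 56 °C is too low for a premature Claisen shift.

Step 7
Reactants: 11 5-hydroxy-2,2-dimethyl-7-[(2-methylbut-3-yn-2-yl)oxy]-4H-1,3-benzodioxin-4-one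
Product: 12 5-(methoxymethoxy)-2,2-dimethyl-7-[(2-methylbut-3-yn-2-yl)oxy]-4H-1,3-benzodioxin-4-one
Conditions: NaH (1.1 equiv), MOMCl, DMF, 0 °C
Reagents that add atoms: chloromethyl methyl ether, COCCl
Why: Williamson-type MOM protection removes the chelated phenol, which would otherwise quench the enolate and, as a phenoxide, deactivate the acyl carbon in the next step.

Step 8
Reactants: 8 (2R)-2-(2-hydroxypropan-2-yl)-8-(methoxymethoxy)-3,4-dihydro-1-benzoxepin-5(2H)-one; 12 5-(methoxymethoxy)-2,2-dimethyl-7-[(2-methylbut-3-yn-2-yl)oxy]-4H-1,3-benzodioxin-4-one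
Product: 15 (R)-5,4'-dihydroxy-7-[(2-methylbut-3-yn-2-yl)oxy]flavone bridged from C3 to the 2'-oxygen by CH2–CH[C(CH3)2OH] (oxepine ring), via dilithio enolate 13 (not isolated), via 1,3-diketone 14 (not isolated)
Conditions: LiN(SiMe3)2 (3.5 equiv), THF, −78 °C; add 12, −78 to 0 °C; then 2 M HCl in MeOH, 45 °C
Reagents that add atoms: lithium hexamethyldisilazide, [Li]N([Si](C)(C)C)[Si](C)(C)C (lithium of 13 only)
Why: In a crossed Claisen condensation the only enolisable carbon of 8 attacks the benzodioxinone carbonyl, which collapses with loss of acetone to free an ortho-phenol, and acid then cleaves both MOM groups and cyclodehydrates the 1,3-diketone (flavone synthesis) on a now symmetric ring A, so only one pyrone can form, the C4 epimers converge to an sp2 carbon, the poorly ionising tertiary propargyl ether and β-aryloxy tertiary alcohol survive, and the remote (R) centre is untouched.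

Step 9
Reactants: 15 (R)-5,4'-dihydroxy-7-[(2-methylbut-3-yn-2-yl)oxy]flavone bridged from C3 to the 2'-oxygen by CH2–CH[C(CH3)2OH]
Product: 18 target CNP0329736.1 (R)-5,4'-dihydroxy-6'',6''-dimethylpyrano[2'',3'':7,8]flavone carrying the same C3–CH2–CH[C(CH3)2OH]–O–C2' oxepine bridge, via 8-allenyl-7-phenol 16 (not isolated), via ortho-quinone methide 17 (not isolated)
Conditions: DMF, 140 °C, argon, 8 h
Reagents that add atoms: none
Why: The aromatic propargyl Claisen [3,3] shift delivers the C5 unit to C8, because the pyrone gives the C7–C8 bond the higher double-bond character (as in the angular acronycine and pyranoxanthone series), and tautomerisation, a 1,5-H shift and an oxa-6π electrocyclisation then close the 2,2-dimethylpyran without touching the (R) centre.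

## Compound list

1 | (2R)-5-oxotetrahydrofuran-2-carboxylic acid | O=C1CC[C@H](C(=O)O)O1 | starting material
2 | ethyl (2R)-5-oxotetrahydrofuran-2-carboxylate | O=C1CC[C@H](C(=O)OCC)O1 | intermediate
3 | (5R)-5-(2-hydroxypropan-2-yl)dihydrofuran-2(3H)-one | O=C1CC[C@H](C(C)(C)O)O1 | intermediate
4 | 4-bromo-3-fluorophenol | Oc1ccc(Br)c(F)c1 | starting material
5 | 1-bromo-2-fluoro-4-(methoxymethoxy)benzene | COCOc1ccc(Br)c(F)c1 | intermediate
6 | [2-fluoro-4-(methoxymethoxy)phenyl]lithium | COCOc1ccc([Li])c(F)c1 | intermediate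
7 | (4R)-1-[2-fluoro-4-(methoxymethoxy)phenyl]-4,5-dihydroxy-5-methylhexan-1-one | COCOc1ccc(C(=O)CC[C@H](C(C)(C)O)O)c(F)c1 | intermediate
8 | (2R)-2-(2-hydroxypropan-2-yl)-8-(methoxymethoxy)-3,4-dihydro-1-benzoxepin-5(2H)-one | COCOc1ccc2C(=O)CC[C@H](C(C)(C)O)Oc2c1 | intermediate
9 | 5,7-dihydroxy-2,2-dimethyl-4H-1,3-benzodioxin-4-one | CC1(C)OC(=O)c2c(O)cc(O)cc2O1 | starting material
10 | 3-chloro-3-methylbut-1-yne | C#CC(C)(C)Cl | starting material
11 | 5-hydroxy-2,2-dimethyl-7-[(2-methylbut-3-yn-2-yl)oxy]-4H-1,3-benzodioxin-4-one | CC1(C)OC(=O)c2c(O)cc(OC(C)(C)C#C)cc2O1 | intermediate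
12 | 5-(methoxymethoxy)-2,2-dimethyl-7-[(2-methylbut-3-yn-2-yl)oxy]-4H-1,3-benzodioxin-4-one | CC1(C)OC(=O)c2c(OCOC)cc(OC(C)(C)C#C)cc2O1 | intermediate
13 | dilithium salt of 8 (C4–C5 enolate and tertiary alkoxide) | COCOc1ccc2C(O[Li])=CC[C@H](C(C)(C)O[Li])Oc2c1 | intermediate
14 | (2R,4RS)-4-{2-hydroxy-6-(methoxymethoxy)-4-[(2-methylbut-3-yn-2-yl)oxy]benzoyl}-2-(2-hydroxypropan-2-yl)-8-(methoxymethoxy)-3,4-dihydro-1-benzoxepin-5(2H)-one | COCOc1ccc2C(=O)C(C(=O)c3c(O)cc(OC(C)(C)C#C)cc3OCOC)C[C@H](C(C)(C)O)Oc2c1 | intermediate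
15 | (R)-5,4'-dihydroxy-7-[(2-methylbut-3-yn-2-yl)oxy]flavone with C3–CH2–CH[C(CH3)2OH]–O–C2' oxepine bridge | C#CC(C)(C)Oc1cc(O)c2c(=O)c3c(oc2c1)-c1ccc(O)cc1O[C@@H](C(C)(C)O)C3 | intermediate
16 | (R)-5,7,4'-trihydroxy-8-(3-methylbuta-1,2-dienyl)flavone with the same oxepine bridge | CC(C)=C=Cc1c(O)cc(O)c2c(=O)c3c(oc12)-c1ccc(O)cc1O[C@@H](C(C)(C)O)C3 | intermediate
17 | (R)-ortho-quinone methide: 7-oxo-8-(3-methylbut-2-enylidene) tautomer of 16, vinyl group cis to C7=O | CC(C)=C/C=C1\C(=O)C=C(O)C2=C1OC1=C(C2=O)C[C@H](C(C)(C)O)Oc2cc(O)ccc12 | intermediate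
18 | CNP0329736.1, (R) at the oxepine O–CH | CC1(C)C=Cc2c(cc(O)c3c(=O)c4c(oc23)-c2ccc(O)cc2O[C@@H](C(C)(C)O)C4)O1 | target

## Step count and risks

Total steps: 9. Longest linear sequence: 6 (steps 1, 2, 4, 5, 8, 9).

**Step 5 (oxepine SNAr).** Base also gives the ketone enolate and the five-membered hemiketal anion. Both switch off the activating carbonyl, and a seven-membered closure can lose to oligomerisation.

The fallback sets out from 3 and comes back at 8. 3-Bromo-4-iodophenol is MOM-protected (NaH, MOMCl) to 2-bromo-1-iodo-4-(methoxymethoxy)benzene F1. Selective iodine–magnesium exchange (i-PrMgCl·LiCl, THF, −20 °C) gives [2-bromo-4-(methoxymethoxy)phenyl]magnesium chloride F2. This adds to 3, whose hydroxyl is first deprotonated with one more equivalent of i-PrMgCl, to give (4R)-1-[2-bromo-4-(methoxymethoxy)phenyl]-4,5-dihydroxy-5-methylhexan-1-one F3. The ring is then closed by palladium-catalysed intramolecular C–O coupling (Pd(OAc)2, RockPhos, Cs2CO3, toluene, 90 °C) to 8. The aryl–oxygen bond now forms by reductive elimination from an arylpalladium alkoxide, so it no longer depends on carbonyl activation, and the C–O bond of the stereocentre is again untouched.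

**Step 8 (C-acylation with an electron-rich, ortho-substituted acyl donor).** The Claisen condensation at a ring methylene may be slow. It may also lose to O-acylation or to attack of the amide base on 12.

The fallback sets out from 12 and enolate 13 and comes back at 15. Compound 12 is reduced with i-Bu2AlH (CH2Cl2, −78 °C), and the lactol collapses with loss of acetone to 2-hydroxy-6-(methoxymethoxy)-4-[(2-methylbut-3-yn-2-yl)oxy]benzaldehyde F4. This is capped (NaH, MOMCl) as 2,6-bis(methoxymethoxy)-4-[(2-methylbut-3-yn-2-yl)oxy]benzaldehyde F5. The much more electrophilic aldehyde takes up enolate 13 at −78 °C in an aldol addition to give the β-hydroxy ketone F6 as a diastereomer mixture. Dess–Martin oxidation, to which the tertiary alcohol is inert, gives the tris-MOM 1,3-diketone F7. The same HCl/MeOH treatment then delivers 15.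

**Step 9 (C8 against C6 in the Claisen shift).** The 5-OH···O=C chelate favours the opposite bond fixation, so some or much of the linear 6,7-pyrano isomer may form.

The fallback sets out from 15 and comes back at 18. Ac2O in pyridine (no DMAP, so the tertiary alcohol is spared) gives the 5,4'-diacetate of the propargyl ether F8. In F8 the chelate is gone, C6 is flanked by two oxygen substituents, and only the pyrone fixes the bond order, as in 7-allyloxy and 7-propargyloxy flavones that lack a 5-OH. Heating (DMF, 140 °C) gives the angular pyranoflavone 5,4'-diacetate F9, and K2CO3 in MeOH at 0 °C releases 18.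

## Further compounds

F1 | step 5 | 2-bromo-1-iodo-4-(methoxymethoxy)benzene | COCOc1ccc(I)c(Br)c1
F2 | step 5 | [2-bromo-4-(methoxymethoxy)phenyl]magnesium chloride | COCOc1ccc([Mg]Cl)c(Br)c1
F3 | step 5 | (4R)-1-[2-bromo-4-(methoxymethoxy)phenyl]-4,5-dihydroxy-5-methylhexan-1-one | COCOc1ccc(C(=O)CC[C@H](C(C)(C)O)O)c(Br)c1
F4 | step 8 | 2-hydroxy-6-(methoxymethoxy)-4-[(2-methylbut-3-yn-2-yl)oxy]benzaldehyde | O=Cc1c(O)cc(OC(C)(C)C#C)cc1OCOC
F5 | step 8 | 2,6-bis(methoxymethoxy)-4-[(2-methylbut-3-yn-2-yl)oxy]benzaldehyde | O=Cc1c(OCOC)cc(OC(C)(C)C#C)cc1OCOC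
F6 | step 8 | (2R)-4-{hydroxy[2,6-bis(methoxymethoxy)-4-[(2-methylbut-3-yn-2-yl)oxy]phenyl]methyl}-2-(2-hydroxypropan-2-yl)-8-(methoxymethoxy)-3,4-dihydro-1-benzoxepin-5(2H)-one, diastereomer mixture | COCOc1ccc2C(=O)C(C(O)c3c(OCOC)cc(OC(C)(C)C#C)cc3OCOC)C[C@H](C(C)(C)O)Oc2c1
F7 | step 8 | (2R,4RS)-4-{2,6-bis(methoxymethoxy)-4-[(2-methylbut-3-yn-2-yl)oxy]benzoyl}-2-(2-hydroxypropan-2-yl)-8-(methoxymethoxy)-3,4-dihydro-1-benzoxepin-5(2H)-one | COCOc1ccc2C(=O)C(C(=O)c3c(OCOC)cc(OC(C)(C)C#C)cc3OCOC)C[C@H](C(C)(C)O)Oc2c1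
F8 | step 9 | 5,4'-di-O-acetyl derivative of 15 | C#CC(C)(C)Oc1cc(OC(C)=O)c2c(=O)c3c(oc2c1)-c1ccc(OC(C)=O)cc1O[C@@H](C(C)(C)O)C3
F9 | step 9 | 5,4'-di-O-acetyl derivative of 18 | CC1(C)C=Cc2c(cc(OC(C)=O)c3c(=O)c4c(oc23)-c2ccc(OC(C)=O)cc2O[C@@H](C(C)(C)O)C4)O1
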